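The data come from a simulation with made-up constants, and the scatter is random.

the same everywhere: E 46 µM; D 5.2 µM
- south: J 0.022 M; run made earlier
- south-west: J 1.7 M; run made earlier
- dawn: J 0.015 M; time 8.0 min
- winter: J 0.050 M; time 8.0 min
- noon: J 0.15 M; time 8.0 min
- midnight: J 0.50 M; time 8.0 min
- summer: J 1.5 M; time 8.0 min

| south: time / min | south: Z / % | south-west: time / min | south-west: Z / % |
|---|---|---|---|
| 0.200 | 7.1 | 0.200 | 0.9 |
| 0.667 | 19.9 | 0.667 | 1.8 |
| 1.00 | 28.9 | 1.00 | 1.9 |
| 1.50 | 38.9 | 1.50 | 3.6 |
| 2.50 | 54.0 | 2.50 | 4.2 |
| 3.00 | 60.5 | 3.00 | 1.7 |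
| 4.00 | 68.2 | 4.00 | 5.2 |

(each reading ± 1 percentage point)

- "hardly changes" means that all values lie within two and a half points (for a concentration: within two and a half percent of the largest)

- [Z] at the end for dawn, winter, noon, midnight, summer, in this order
- the course of these numbers from the first flask to the last (falls, then rises / falls all the way / rises, then falls / hardly changes / rises all the way)

1. At early times the south flask, with J charged c = 0.022 M, makes Z at 0.00636 M min⁻¹ on average over the first 1.00 min. The south-west flask, with c = 1.7 M, reads 1.9% at 1.00 min, and with a scatter of 1 percentage point on so small a reading I take no rate from it. As a share of the J charged, that reading stands below the south flask's 28.9% at the same time, though the south-west charge is 77.3 times larger.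

2. In the south-west flask the four readings from 1.50 min to 4.00 min run 3.6%, 4.2%, 1.7%, 5.2%, each with a scatter of 1 point, so I can't tell from them whether Z is still climbing there. Their mean, as an amount, is W = 0.0625 M, a rough reading taken over a stretch in which Z may still be rising, and I call it the ceiling, my estimate of the Z that a J-rich flask ends with. It is 3.68% of the J charged there. Z readings don't show where the other J goes, and I don't need that here.

3. Two amounts are then set against each other, c and W. For c far below W, I expect Z close to c; for c far above W, close to W. I join these limits as Z = cW/(c+W), so the share of J ending as Z (the selectivity) is W/(c+W).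

4. For the south flask this share is 74.0%. The reading at 4.00 min is 68.2%, up from 60.5% at 3.00 min. The asked time 8.0 min is twice the time of that last reading, so I use the rule for the end.

5. My row is 0.0121 M, 0.0278 M, 0.0441 M, 0.0555 M, 0.0600 M, rising all the way.

6. The forecast gives 0.012 M, 0.036 M, 0.078 M, 0.112 M, 0.124 M, rises all the way, holding that “the catalyst is dying”; its last value stands above mine.

7. The flasks give 0.0127 M, 0.0309 M, 0.0493 M, 0.0606 M, 0.0646 M: rises all the way.

    J + E → X (k = 200 M⁻¹ s⁻¹)
    X → E + Z (k = 12.0 s⁻¹)
    E + D → L (k = 1.20 × 10⁵ M⁻¹ s⁻¹)
    2 J → Q (k = 0.0750 M⁻¹ s⁻¹)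

8. In summer at 8.00 min, Q, the other product, with each Q counted as two J, holds 95.6% of the J charged, Z holds 4.31%, and J left is 0.12%. There my 0.0600 M stands below the flask's 0.0646 M. For midnight W/(c+W) is 11.1%, and the midnight flask at 8.00 min holds Z at 12.1% of the J charged.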